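Everything rests on cutting the piperidine at C6': this ring carbon carries only hydrogens and sits between C5' and N1', which is a tertiary N-methyl nitrogen. Ring closure can therefore be a carbonylation. Rhodium-catalysed hydroformylation of the terminal alkene of (R)-1-aryl-N-methylbut-3-en-1-amine 13 (aryl = 4-methoxy-2,6-bis(MOM-oxy)phenyl), with in-situ reductive amination, brings in CO as C6' and forms C5'–C6' and N1'–C6' in one operation while C2' is left alone. The MOM ethers are kept to the end: they mask the phenols flanking the benzylic amine, direct the lithiation that attaches the flavone C2–C4 unit as an ynone, and are lost in the acid step that closes the pyranone ring.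

Key step: step 6

Remark: piperidine atoms are primed and flavone atoms unprimed; C2' keeps the ranking N > aryl > CH2 > H from 10 to 24, so its R descriptor is constant; amide 20 is assumed not to be reliably purchasable and is made in one step.

Step 1
Reactants: 1 5-methoxyresorcinol; 2 chloromethyl methyl ether
Product: 3 1-methoxy-3,5-bis(methoxymethoxy)benzene
Conditions: NaH, DMF, 0 °C → rt
Reagents that add atoms: chloromethyl methyl ether, COCCl
Why: Williamson-type O-alkylation of both phenoxides by the reactive α-chloro ether should give the symmetrical bis-acetal, which also supplies the directing groups used in steps 2 and 8.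

Step 2
Reactants: 3 1-methoxy-3,5-bis(methoxymethoxy)benzene; 4 N,N-dimethylformamide
Product: 6 4-methoxy-2,6-bis(methoxymethoxy)benzaldehyde, via aryllithium 5 (not isolated)
Conditions: n-BuLi, TMEDA, THF, 0 °C; DMF, 0 °C → rt; aq. NH4Cl
Reagents that add atoms: N,N-dimethylformamide, CN(C)C=O
Why: Directed ortho-metalation should occur at the C–H between the two OMOM groups, the site acidified and chelated by both of the stronger directing groups, and the aryllithium is then formylated by DMF.

Step 3
Reactants: 6 4-methoxy-2,6-bis(methoxymethoxy)benzaldehyde; 7 (S)-2-methylpropane-2-sulfinamide; 8 allyl bromide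
Product: 10 (S)-N-[(1R)-1-[4-methoxy-2,6-bis(methoxymethoxy)phenyl]but-3-en-1-yl]-2-methylpropane-2-sulfinamide, via N-sulfinyl aldimine 9 (not isolated)
Conditions: Ti(OEt)4, THF, 60 °C; then In powder, allyl bromide, 60 °C; aq. NaCl work-up
Reagents that add atoms: (S)-2-methylpropane-2-sulfinamide, CC(C)(C)[S@](=O)N; allyl bromide, C=CCBr
Why: One-pot tert-butanesulfinyl imine condensation and Barbier-type indium allylation, in which the allylindium adds through a chair-like transition state with the metal held by the sulfinyl oxygen, so the (S)-sulfinyl group should direct allyl to the Re face of the E-aldimine and set the future C2' as R.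

Step 4
Reactants: 10 (S)-N-[(1R)-1-[4-methoxy-2,6-bis(methoxymethoxy)phenyl]but-3-en-1-yl]-2-methylpropane-2-sulfinamide; 11 iodomethane
Product: 12 (S)-N-[(1R)-1-[4-methoxy-2,6-bis(methoxymethoxy)phenyl]but-3-en-1-yl]-N,2-dimethylpropane-2-sulfinamide
Conditions: NaH, DMF, 0 °C → rt; MeI
Reagents that add atoms: iodomethane, CI
Why: N-alkylation of the sulfinamide anion, the only acidic site, should stop cleanly at the mono-methyl stage because the product has no N–H left, and neither the carbon nor the sulfur stereocentre takes part.

Step 5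
Reactants: 12 (S)-N-[(1R)-1-[4-methoxy-2,6-bis(methoxymethoxy)phenyl]but-3-en-1-yl]-N,2-dimethylpropane-2-sulfinamide
Product: 13 (1R)-1-[4-methoxy-2,6-bis(methoxymethoxy)phenyl]-N-methylbut-3-en-1-amine
Conditions: HCl (4 M in dioxane, 2.2 equiv), MeOH, 0 °C; NaHCO3 work-up
Reagents that add atoms: none
Why: Acid-mediated S–N cleavage of the sulfinamide (auxiliary removal by sulfinyl transfer to methanol) is much faster at 0 °C than hydrolysis of aryl MOM acetals, so a limited charge of HCl should free the secondary amine with both MOM groups and the C–N stereocentre intact.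

Step 6
Reactants: 13 (1R)-1-[4-methoxy-2,6-bis(methoxymethoxy)phenyl]-N-methylbut-3-en-1-amine; 14 carbon monoxide
Product: 17 (2R)-2-[4-methoxy-2,6-bis(methoxymethoxy)phenyl]-1-methylpiperidine, via amino aldehyde 15 (not isolated), via cyclic enamine 16 (not isolated)
Conditions: [Rh(cod)2]BF4 (2 mol%), Xantphos (4 mol%), CO (8 bar), H2 (32 bar), toluene/MeOH 1:1, 110 °C
Reagents that add atoms: carbon monoxide, [C-]#[O+]
Why: The Xantphos-ligated rhodium hydride adds to the monosubstituted alkene with rhodium at the terminal carbon C5', CO insertion and hydrogenolysis give the linear amino aldehyde 15, the N-methylamine attacks the formyl carbon in a 6-exo-trig closure, the hemiaminal loses water to the iminium/enamine 16, and rhodium hydride hydrogenates this to the piperidine. The closest known reaction types are hydroaminomethylation of terminal alkenes with secondary amines and the cyclohydrocarbonylation of homoallylic amine derivatives to six-membered aza-rings. No new stereocentre is formed: C2' undergoes no bond change and the transient unsaturation lies at C5'–C6' and N1'–C6', so the configuration from step 3 is carried through. The step needs linear rather than branched hydroformylation, since the branched aldehyde would end in a 4-methylpyrrolidine; the wide-bite-angle diphosphine on a terminal alkene secures this and also occupies the sites an amine-chelated branched alkyl would need. It also needs hydrogenation of the enamine and not of the starting alkene, which the CO pressure and the protic co-solvent (iminium formation) favour. Both phenols stay masked as MOM ethers and the amine buffers the medium, so ionisation of the benzylic C–N bond through an ortho-quinone methide is not available at this temperature.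

Step 7
Reactants: 18 3-phenylprop-2-ynoic acid; 19 N,O-dimethylhydroxylamine hydrochloride
Product: 20 N-methoxy-N-methyl-3-phenylprop-2-ynamide
Conditions: EDC·HCl, N-methylmorpholine, CH2Cl2, 0 °C → rt
Reagents that add atoms: N,O-dimethylhydroxylamine hydrochloride, CNOC.Cl
Why: Carbodiimide-mediated amide coupling, in which the O-acylisourea formed at 0 °C is intercepted by the liberated hydroxylamine, should give the Weinreb amide of the alkynoic acid.

Step 8
Reactants: 17 (2R)-2-[4-methoxy-2,6-bis(methoxymethoxy)phenyl]-1-methylpiperidine; 20 N-methoxy-N-methyl-3-phenylprop-2-ynamide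
Product: 22 1-[6-methoxy-2,4-bis(methoxymethoxy)-3-[(2R)-1-methylpiperidin-2-yl]phenyl]-3-phenylprop-2-yn-1-one, via aryllithium 21 (not isolated)
Conditions: n-BuLi, TMEDA, THF, 0 °C; 20, −78 °C; aq. NH4Cl at −78 °C
Reagents that add atoms: N-methoxy-N-methyl-3-phenylprop-2-ynamide, CON(C)C(=O)C#Cc1ccccc1
Why: Directed ortho-metalation followed by Weinreb ketone synthesis: the two remaining aromatic C–H positions are equivalent and each is flanked by OMOM and OMe, and the chelated N-methoxy adduct should hold the addition at the ketone stage until the cold quench.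

Step 9
Reactants: 22 1-[6-methoxy-2,4-bis(methoxymethoxy)-3-[(2R)-1-methylpiperidin-2-yl]phenyl]-3-phenylprop-2-yn-1-one
Product: 24 7-hydroxy-5-methoxy-8-[(2R)-1-methylpiperidin-2-yl]-2-phenyl-4H-chromen-4-one, via dihydroxy ynone 23 (not isolated)
Conditions: HCl (1.25 M in MeOH), 50 °C; NaHCO3 work-up to pH 8, no heating of the free base
Reagents that add atoms: none
Why: Acid transacetalisation removes both MOM groups and the freed phenol ortho to the carbonyl should add to the protonated ynone in a 6-endo-dig oxa-Michael closure to the 4-pyranone ring, while the amine stays protonated and the ring is acyl-deactivated, which disfavours retro-Mannich or quinone-methide ionisation at C2'.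

Compound list
1 | 5-methoxyresorcinol (5-methoxybenzene-1,3-diol) | COc1cc(O)cc(O)c1 | starting material
2 | chloromethyl methyl ether | COCCl | starting material
3 | 1-methoxy-3,5-bis(methoxymethoxy)benzene | COCOc1cc(OC)cc(OCOC)c1 | intermediate
4 | N,N-dimethylformamide | CN(C)C=O | starting material
5 | [4-methoxy-2,6-bis(methoxymethoxy)phenyl]lithium | [Li]c1c(OCOC)cc(OC)cc1OCOC | intermediate
6 | 4-methoxy-2,6-bis(methoxymethoxy)benzaldehyde | COCOc1cc(OC)cc(OCOC)c1C=O | intermediate
7 | (S)-2-methylpropane-2-sulfinamide | CC(C)(C)[S@](=O)N | starting material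
8 | allyl bromide (3-bromoprop-1-ene) | C=CCBr | starting material
9 | (S,E)-N-{[4-methoxy-2,6-bis(methoxymethoxy)phenyl]methylidene}-2-methylpropane-2-sulfinamide | CC(C)(C)[S@](=O)/N=C/c1c(OCOC)cc(OC)cc1OCOC | intermediate
10 | (S)-N-[(1R)-1-[4-methoxy-2,6-bis(methoxymethoxy)phenyl]but-3-en-1-yl]-2-methylpropane-2-sulfinamide | CC(C)(C)[S@](=O)N[C@H](CC=C)c1c(OCOC)cc(OC)cc1OCOC | intermediate
11 | iodomethane | CI | starting material
12 | (S)-N-[(1R)-1-[4-methoxy-2,6-bis(methoxymethoxy)phenyl]but-3-en-1-yl]-N,2-dimethylpropane-2-sulfinamide | CC(C)(C)[S@](=O)N(C)[C@H](CC=C)c1c(OCOC)cc(OC)cc1OCOC | intermediate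
13 | (1R)-1-[4-methoxy-2,6-bis(methoxymethoxy)phenyl]-N-methylbut-3-en-1-amine | COCOc1cc(OC)cc(OCOC)c1[C@@H](CC=C)NC | intermediate
14 | carbon monoxide | [C-]#[O+] | starting material
15 | (5R)-5-[4-methoxy-2,6-bis(methoxymethoxy)phenyl]-5-(methylamino)pentanal | CN[C@H](CCCC=O)c1c(OCOC)cc(OC)cc1OCOC | intermediate
16 | (2R)-2-[4-methoxy-2,6-bis(methoxymethoxy)phenyl]-1-methyl-1,2,3,4-tetrahydropyridine | CN1C=CCC[C@@H]1c1c(OCOC)cc(OC)cc1OCOC | intermediate
17 | (2R)-2-[4-methoxy-2,6-bis(methoxymethoxy)phenyl]-1-methylpiperidine | COCOc1cc(OC)cc(OCOC)c1[C@H]1CCCCN1C | intermediate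
18 | 3-phenylprop-2-ynoic acid | OC(=O)C#Cc1ccccc1 | starting material
19 | N,O-dimethylhydroxylamine hydrochloride | CNOC.Cl | starting material
20 | N-methoxy-N-methyl-3-phenylprop-2-ynamide | CON(C)C(=O)C#Cc1ccccc1 | intermediate
21 | [6-methoxy-2,4-bis(methoxymethoxy)-3-[(2R)-1-methylpiperidin-2-yl]phenyl]lithium | [Li]c1c(OC)cc(OCOC)c([C@H]2CCCCN2C)c1OCOC | intermediate
22 | 1-[6-methoxy-2,4-bis(methoxymethoxy)-3-[(2R)-1-methylpiperidin-2-yl]phenyl]-3-phenylprop-2-yn-1-one | COCOc1cc(OC)c(C(=O)C#Cc2ccccc2)c(OCOC)c1[C@H]1CCCCN1C | intermediate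
23 | 1-[2,4-dihydroxy-6-methoxy-3-[(2R)-1-methylpiperidin-2-yl]phenyl]-3-phenylprop-2-yn-1-one | COc1cc(O)c([C@H]2CCCCN2C)c(O)c1C(=O)C#Cc1ccccc1 | intermediate
24 | 7-hydroxy-5-methoxy-8-[(2R)-1-methylpiperidin-2-yl]-2-phenyl-4H-chromen-4-one | COc1cc(O)c([C@H]2CCCCN2C)c2oc(-c3ccccc3)cc(=O)c12 | target

Total step count: 9. Longest linear sequence: 8 (steps 1–6, 8 and 9; step 7 is a one-step side branch).

Steps most likely to fail

Step 6. The hydroformylation may run at the internal carbon under amine coordination, the alkene may isomerise, or the sequence may stall before the enamine is hydrogenated. The fallback closes the ring by olefin metathesis instead of carbonylation; it sets out from 10 and comes back at 17. Sulfinamide 10 would be N-allylated (NaH, allyl bromide 8, DMF, 0 °C) to the N-allyl sulfinamide diene F1. Ring-closing metathesis with the second-generation Grubbs catalyst RuCl2(H2IMes)(PCy3)(=CHPh) in CH2Cl2 at 40 °C should give the N-sulfinyl tetrahydropyridine F2. Brief HCl/MeOH at 0 °C would remove the sulfinyl group to give the secondary-amine tetrahydropyridine F3. Reductive methylation (aq. CH2O, NaBH(OAc)3, 1,2-dichloroethane) would give the N-methyl tetrahydropyridine F4, and hydrogenation of the ring alkene (H2, PtO2, EtOAc, rt) should return piperidine 17. Here C6' comes from the N-allyl CH2.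

Step 3. Facial selectivity may be poor if an ortho MOM oxygen competes with the sulfinyl oxygen for the metal, and imine formation at the doubly ortho-substituted aldehyde may be slow. The fallback gives up auxiliary control for a racemic synthesis with resolution; it sets out from 6 and comes back at 13, bypassing steps 4 and 5. Aldehyde 6 would be condensed with methylamine (MeNH2 in THF, MgSO4) to the N-methyl aldimine F5. Allylmagnesium bromide (CH2=CHCH2MgBr, from allyl bromide 8 and Mg) in Et2O at 0 °C should add to give the racemic homoallylic N-methylamine F6. Preparative chromatography on a chiral stationary phase would then deliver the (R)-enantiomer 13.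

Step 9. The ynone may close in the 5-exo mode, acetal cleavage may be incomplete, or prolonged acid exposure may erode configuration. The fallback replaces the ynone by a 1,3-diketone, which can only close to the six-membered pyranone; it sets out from 17 and comes back at 24. Piperidine 17 would be lithiated as in step 8 and trapped with N-methoxy-N-methylacetamide to give the aryl methyl ketone F7. Crossed Claisen condensation with methyl benzoate (NaH, THF, reflux) should give the 1,3-diketone F8. Methanolic HCl at 50 °C would then remove both MOM groups and cyclodehydrate the diketone to 24.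

Further compounds
F1 | step 6 | (S)-N-allyl-N-[(1R)-1-[4-methoxy-2,6-bis(methoxymethoxy)phenyl]but-3-en-1-yl]-2-methylpropane-2-sulfinamide | CC(C)(C)[S@](=O)N(CC=C)[C@H](CC=C)c1c(OCOC)cc(OC)cc1OCOC
F2 | step 6 | (2R)-1-[(S)-tert-butylsulfinyl]-2-[4-methoxy-2,6-bis(methoxymethoxy)phenyl]-1,2,3,6-tetrahydropyridine | CC(C)(C)[S@](=O)N1CC=CC[C@@H]1c1c(OCOC)cc(OC)cc1OCOC
F3 | step 6 | (2R)-2-[4-methoxy-2,6-bis(methoxymethoxy)phenyl]-1,2,3,6-tetrahydropyridine | N1CC=CC[C@@H]1c1c(OCOC)cc(OC)cc1OCOC
F4 | step 6 | (2R)-2-[4-methoxy-2,6-bis(methoxymethoxy)phenyl]-1-methyl-1,2,3,6-tetrahydropyridine | CN1CC=CC[C@@H]1c1c(OCOC)cc(OC)cc1OCOC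
F5 | step 3 | (E)-1-[4-methoxy-2,6-bis(methoxymethoxy)phenyl]-N-methylmethanimine | C/N=C/c1c(OCOC)cc(OC)cc1OCOC
F6 | step 3 | rac-1-[4-methoxy-2,6-bis(methoxymethoxy)phenyl]-N-methylbut-3-en-1-amine | CNC(CC=C)c1c(OCOC)cc(OC)cc1OCOC
F7 | step 9 | 1-[6-methoxy-2,4-bis(methoxymethoxy)-3-[(2R)-1-methylpiperidin-2-yl]phenyl]ethan-1-one | COCOc1cc(OC)c(C(C)=O)c(OCOC)c1[C@H]1CCCCN1C
F8 | step 9 | 1-[6-methoxy-2,4-bis(methoxymethoxy)-3-[(2R)-1-methylpiperidin-2-yl]phenyl]-3-phenylpropane-1,3-dione | COCOc1cc(OC)c(C(=O)CC(=O)c2ccccc2)c(OCOC)c1[C@H]1CCCCN1C
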